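The meeting had 4 questions before it, and the secretary set them down with the flasks and the earlier runs.

- the best flask by amount of target, in percent of the starting material charged; "all alike" if 1.5 percentage points covers them all (teal / green / red / all alike)
- amount of target at the end, in percent of the starting material charged, teal
- amount of target at the end, in percent of the starting material charged, green
- amount of target at the end, in percent of the starting material charged, red

| flask | starting material | coupling partner | second substrate | protic impurity | temperature | remark | time |
|---|---|---|---|---|---|---|---|
| larch | 10 mM | 60 mM | 20 mM | 2 mM | −25 °C | run made earlier |  |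
| elm | 15 mM | 60 mM | 20 mM | 2 mM | −12 °C | run made earlier |  |
| teal | 20 mM | 60.0 mM | 20.0 mM | 2.00 mM |  | at −20 °C until 8.0 min, from then on at −5 °C | 25 min |
| green | 20 mM | 60.0 mM | 20.0 mM | 2.00 mM | −5 °C |  | 25 min |
| red | 20 mM | 60.0 mM | 20.0 mM | 2.00 mM | −20 °C |  | 25 min |

- larch (time / min: target / %, starting material / %): 4.00: 24, 64; 6.00: 26, 59; 10.0: 33, 51; 20.0: 36, 45; 40.0: 37, 45
- elm (time / min: target / %, starting material / %): 3.00: 25, 63; 6.00: 27, 61; 10.0: 23, 63; 12.0: 29, 61; 15.0: 25, 59

(scatter of a reading: 1.5 percentage points)



The analyst reported that the larch run stops moving from about 20.0 min, with target and starting material both still present, although coupling partner was charged in excess (60 mM against 10 mM). She argued that such a stop looks like a balance, not an exhausted reagent.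

The kineticist added that a part of the charge goes missing. Target and starting material sum to 82.0% at the last larch reading, while removing one equivalent of protic impurity leaves 80.0%. In elm at 6.00 min the sum is 88.0% against 86.7%. He therefore proposed that the new flasks, with 20 mM of starting material, keep 90.0% of the charge to share between the two.

As secretary I proposed reading that share as a ratio r, target over starting material, with r equal to one, the even case, as the zero of the scale. The plateau readings give 0.811 at −25 °C and, averaging every elm reading, 0.420 at −12 °C. Both lie below even, and the warmer run, elm, lies lower. The two runs also differ in their charge of starting material, but setting that aside and taking ln r as straight in temperature, I get r of 0.630 at −20 °C and 0.295 at −5 °C.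

Dividing by the charged partner gives the plateau quotient, [target]/([starting material] times the charged [coupling partner]), an apparent equilibrium constant, of 4.91 M⁻¹ at −5 °C. The even point lies at 203 mM of partner, more than the 60.0 mM charged.

The process chemist noted that teal spends 17.0 min warm, more than the 3.00 min at which elm already read level, so a balance should follow its last temperature. I therefore reckoned 20.5% for teal and green, and 34.8% for red.

The forecast, which lies 16 percentage points below this for red, gave all alike, with 19%, 19% and 19% for teal, green and red, holding: “This cap looks independent of temperature”.

The best flask is red, with 33.4% of target, more than the 21.0% of teal and the 21.0% of green.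

    starting material + coupling partner ⇌ target (K = 12.0 M⁻¹, k = 0.0410 M⁻¹ s⁻¹, Ea = 48.0 kJ mol⁻¹, ΔH = −25.0 kJ mol⁻¹)
    second substrate + coupling partner ⇌ second product (K = 5.50 M⁻¹, k = 0.0540 M⁻¹ s⁻¹, Ea = 38.0 kJ mol⁻¹, ΔH = 21.0 kJ mol⁻¹)
    starting material + protic impurity → quenched substrate (k = 0.680 M⁻¹ s⁻¹, Ea = 42.0 kJ mol⁻¹)
    (constants at −20 °C)

Teal held 31.8% of target at 8.00 min, when it was warmed, and 21.0% at 12.5 min. Applied to the 69.0% of starting material left in teal, the quotient and the charged partner give 20.3% of target, where the flask has 21.0%.

In a neighbour flask, which is green with 240 mM of coupling partner, the charge stands above the even point, so the quotient gives r of 1.18 and 48.7% of target. The computed neighbour flask gives 51.5%, and target holds most of the starting material there.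

(The data were generated by integration with constants of no real substance, and the scatter is random.)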